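## Retrosynthetic overview

1. Target 31 ⇒ ring-closing metathesis at C6=C7 of the fully functionalised acyclic diene 30; the 14-membered ring is closed last.
2. 30 ⇒ C12–C13 union of lactone acid 22 (C1–C5, C13–C17) with alkyne 5 (C6–C12) by acyl Sonogashira coupling, then ketone reduction (13S), trans-hydrostannation/methylation (E-C11=C12), OH-directed epoxidation and acetylation.
3. 22 ⇒ cis α-methylene-γ-butyrolactone from dienal 18 and allylic bromide 11 by CrCl2-catalysed asymmetric allylation (sets C1 and C2).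
4. 5 ⇐ (R)-linalool (C8 from the chiral pool); 18 ⇐ propargyl alcohol + allyl bromide; 11 ⇐ propane-1,3-diol + methyl acrylate.
5. Ring order: γ-lactone (step 13), oxirane (step 20), 14-membered carbocycle (step 23).

Numbering used below (cembrane type): C1 ring-fusion CH, C2 lactone CH–O, C3=C4(Me), C5, C6=C7, C8 (Me, OH), C9, C10, C11–C12 oxirane (Me on C12), C13 (OAc), C14; C15 α-carbon, C16 C=O, C17 exocyclic CH2. Target: 1S,2S,8R,11S,12R,13S; 3E,6E; lactone cis-fused.

Assumption: in step 13 the (R,R) ligand is taken to be the enantiomer that favours Re-face addition to the aldehyde; if the sense is the opposite, its (S,S) antipode is used.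

## Route

Step 1
Reactants: 1 (R)-linalool
Product: 2 triethyl{[(3R)-3,7-dimethylocta-1,6-dien-3-yl]oxy}silane
Conditions: Et3SiOTf, 2,6-lutidine, CH2Cl2, −78 to 0 °C
Reagents that add atoms: triethylsilyl triflate, CC[Si](CC)(CC)OS(=O)(=O)C(F)(F)F
Why: A silyl triflate with a hindered pyridine base silylates even a tertiary allylic alcohol (silyl ether formation), masking the C8 hydroxyl, whose R configuration comes from the chiral pool.

Step 2
Reactants: 2 triethyl{[(3R)-3,7-dimethylocta-1,6-dien-3-yl]oxy}silane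
Product: 3 (6R)-2,6-dimethyl-6-(triethylsilyloxy)oct-7-ene-2,3-diol (both C3 epimers)
Conditions: K2OsO2(OH)4 (1 mol %), NMO, acetone–H2O, 0 °C to rt
Reagents that add atoms: N-methylmorpholine N-oxide, C[N+]1([O-])CCOCC1; water, O
Why: K2OsO2(OH)4-catalysed dihydroxylation (Upjohn) is faster at the electron-rich trisubstituted alkene than at the hindered vinyl group next to the quaternary silyloxy carbon, and the new carbinol centre is destroyed in the next step.

Step 3
Reactants: 3 (6R)-2,6-dimethyl-6-(triethylsilyloxy)oct-7-ene-2,3-diol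
Product: 4 (4R)-4-methyl-4-(triethylsilyloxy)hex-5-enal
Conditions: NaIO4, THF–H2O (pH 7), 0 °C to rt
Reagents that add atoms: none
Why: Periodate glycol cleavage of the 1,2-diol gives the aldehyde under neutral conditions that leave the silyl ether and the vinyl group alone.

Step 4
Reactants: 4 (4R)-4-methyl-4-(triethylsilyloxy)hex-5-enal
Product: 5 (3R)-3-methyl-3-(triethylsilyloxy)hept-1-en-6-yne
Conditions: dimethyl (1-diazo-2-oxopropyl)phosphonate, K2CO3, MeOH, 0 °C to rt
Reagents that add atoms: dimethyl (1-diazo-2-oxopropyl)phosphonate, CC(=O)C(=[N+]=[N-])P(=O)(OC)OC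
Why: Ohira–Bestmann (Seyferth–Gilbert) homologation converts the enolisable aldehyde into the terminal alkyne (adding C12) under mild carbonate conditions without touching the stereocentre.

Step 5
Reactants: 6 propane-1,3-diol
Product: 7 3-(tert-butyldimethylsilyloxy)propan-1-ol
Conditions: NaH (1.0 equiv), THF, rt; t-BuMe2SiCl (1.0 equiv)
Reagents that add atoms: tert-butyldimethylsilyl chloride, CC(C)(C)[Si](C)(C)Cl
Why: Monodeprotonation of the symmetric diol gives a poorly soluble monoalkoxide that is silylated once (desymmetrising monosilylation).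

Step 6
Reactants: 7 3-(tert-butyldimethylsilyloxy)propan-1-ol
Product: 8 3-(tert-butyldimethylsilyloxy)propanal
Conditions: TEMPO (10 mol %), PhI(OAc)2, CH2Cl2, rt
Reagents that add atoms: none
Why: Oxoammonium (TEMPO) oxidation with PhI(OAc)2 as terminal oxidant stops at the aldehyde and does not affect the silyl ether.

Step 7
Reactants: 8 3-(tert-butyldimethylsilyloxy)propanal; 9 methyl acrylate
Product: 10 methyl 5-(tert-butyldimethylsilyloxy)-3-hydroxy-2-methylidenepentanoate (racemic)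
Conditions: DABCO (0.5 equiv), MeOH (1 equiv), neat 9 (3 equiv), rt, 4 d
Reagents that add atoms: none
Why: Morita–Baylis–Hillman reaction of the unhindered aldehyde with the acrylate gives the allylic alcohol, whose racemic carbinol centre is removed in the next step.

Step 8
Reactants: 10 methyl 5-(tert-butyldimethylsilyloxy)-3-hydroxy-2-methylidenepentanoate
Product: 11 methyl (2Z)-2-(bromomethyl)-5-(tert-butyldimethylsilyloxy)pent-2-enoate
Conditions: NBS, Me2S, CH2Cl2, 0 °C to rt
Reagents that add atoms: N-bromosuccinimide, O=C1CCC(=O)N1Br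
Why: Corey–Kim-type activation of the allylic alcohol followed by SN2' attack of bromide gives the rearranged primary allylic bromide, the conjugated alkene forming with the ester trans to the chain (2Z) for steric reasons.

Step 9
Reactants: 12 prop-2-yn-1-ol; 13 allyl bromide
Product: 14 hex-5-en-2-yn-1-ol
Conditions: CuI (10 mol %), K2CO3, Bu4NBr (cat.), DMF, rt
Reagents that add atoms: none
Why: CuI-catalysed coupling of the copper acetylide formed in situ with the allylic bromide (sp–sp3 coupling) gives the skipped enyne without protecting the hydroxyl.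

Step 10
Reactants: 14 hex-5-en-2-yn-1-ol
Product: 16 (2Z)-3-iodohexa-2,5-dien-1-ol, via cyclic vinylalanate 15 (not isolated)
Conditions: NaAlH2(OCH2CH2OMe)2 (1.6 equiv), THF, 0 °C to rt; EtOAc quench; I2, THF, −78 to 0 °C
Reagents that add atoms: iodine, II
Why: Alkoxide-directed trans-hydroalumination of the propargylic alcohol places aluminium on C3 in a five-membered alanate, and iodinolysis with retention gives the Z iodide that fixes the later 3E geometry of the target.

Step 11
Reactants: 16 (2Z)-3-iodohexa-2,5-dien-1-ol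
Product: 17 (2E)-3-methylhexa-2,5-dien-1-ol
Conditions: Me2CuLi (4 equiv), Et2O, 0 °C
Reagents that add atoms: lithium dimethylcuprate, [Li+].C[Cu-]C
Why: Cross-coupling of the vinylic iodide with Me2CuLi (Corey–Posner type) replaces iodine by methyl with retention of alkene geometry, giving the E trisubstituted alkene.

Step 12
Reactants: 17 (2E)-3-methylhexa-2,5-dien-1-ol
Product: 18 (2E)-3-methylhexa-2,5-dienal
Conditions: MnO2 (15 equiv), CH2Cl2, rt
Reagents that add atoms: none
Why: MnO2 oxidises the allylic alcohol selectively to the enal under neutral conditions that do not isomerise the E alkene or the skipped diene.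

Step 13
Reactants: 11 methyl (2Z)-2-(bromomethyl)-5-(tert-butyldimethylsilyloxy)pent-2-enoate; 18 (2E)-3-methylhexa-2,5-dienal
Product: 20 (4S,5S)-4-[2-(tert-butyldimethylsilyloxy)ethyl]-3-methylidene-5-[(1E)-2-methylpenta-1,4-dien-1-yl]oxolan-2-one, via syn hydroxy ester 19 (not isolated)
Conditions: CrCl2 (10 mol %), 1,8-bis[(4R)-4-isopropyl-4,5-dihydrooxazol-2-yl]-3,6-diphenyl-9H-carbazole (12 mol %), Et3N (20 mol %), Mn powder (2 equiv), Cp2ZrCl2 (1.1 equiv), THF, rt; 1 M HCl work-up; TsOH·H2O (cat.), CH2Cl2, rt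
Reagents that add atoms: none
Why: In this catalytic asymmetric Nozaki–Hiyama–Kishi-type 2-(alkoxycarbonyl)allylation the allylchromium intermediate from the Z bromide adds through a chair transition state with its γ-substituent axial, which gives the syn adduct and hence the cis lactone on acid-induced lactonisation, while the chiral CrCl2–bis(oxazoline) complex directs attack to the Re face of the aldehyde and so sets 2S and with it 1S.

Step 14
Reactants: 20 (4S,5S)-4-[2-(tert-butyldimethylsilyloxy)ethyl]-3-methylidene-5-[(1E)-2-methylpenta-1,4-dien-1-yl]oxolan-2-one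
Product: 21 (4S,5S)-4-(2-hydroxyethyl)-3-methylidene-5-[(1E)-2-methylpenta-1,4-dien-1-yl]oxolan-2-one
Conditions: HF·pyridine, pyridine, THF, 0 °C to rt
Reagents that add atoms: none
Why: Fluoride-mediated desilylation under mildly acidic conditions removes the primary silyl ether without base-induced oxa-Michael addition to the α-methylene lactone or isomerisation of the skipped diene.

Step 15
Reactants: 21 (4S,5S)-4-(2-hydroxyethyl)-3-methylidene-5-[(1E)-2-methylpenta-1,4-dien-1-yl]oxolan-2-one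
Product: 22 2-[(2S,3S)-4-methylidene-2-[(1E)-2-methylpenta-1,4-dien-1-yl]-5-oxooxolan-3-yl]acetic acid
Conditions: TEMPO (20 mol %), PhI(OAc)2 (2.5 equiv), MeCN–H2O (1:1), rt
Reagents that add atoms: water, O
Why: TEMPO/PhI(OAc)2 in aqueous acetonitrile oxidises the primary alcohol through the aldehyde hydrate to the carboxylic acid while the alkenes and the α-methylene lactone are inert.

Step 16
Reactants: 22 2-[(2S,3S)-4-methylidene-2-[(1E)-2-methylpenta-1,4-dien-1-yl]-5-oxooxolan-3-yl]acetic acid; 5 (3R)-3-methyl-3-(triethylsilyloxy)hept-1-en-6-yne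
Product: 24 (4S,5S)-3-methylidene-5-[(1E)-2-methylpenta-1,4-dien-1-yl]-4-[(7R)-7-methyl-2-oxo-7-(triethylsilyloxy)non-8-en-3-yn-1-yl]oxolan-2-one, via acid chloride 23 (not isolated)
Conditions: 1-chloro-N,N,2-trimethylprop-1-en-1-amine, CH2Cl2, 0 °C to rt; then 5, PdCl2(PPh3)2 (2 mol %), CuI (4 mol %), Et3N, THF, rt
Reagents that add atoms: none
Why: The acid is converted under neutral conditions into its chloride, which undergoes PdCl2(PPh3)2/CuI-catalysed acyl Sonogashira coupling with the terminal alkyne, forming the C12–C13 bond and joining the two halves as an ynone.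

Step 17
Reactants: 24 (4S,5S)-3-methylidene-5-[(1E)-2-methylpenta-1,4-dien-1-yl]-4-[(7R)-7-methyl-2-oxo-7-(triethylsilyloxy)non-8-en-3-yn-1-yl]oxolan-2-one
Product: 25 (4S,5S)-4-[(2S,7R)-2-hydroxy-7-methyl-7-(triethylsilyloxy)non-8-en-3-yn-1-yl]-3-methylidene-5-[(1E)-2-methylpenta-1,4-dien-1-yl]oxolan-2-one
Conditions: Ru[(S,S)-TsDPEN](p-cymene) (amido complex, 2 mol %), i-PrOH, rt
Reagents that add atoms: none
Why: In this Noyori asymmetric transfer hydrogenation the hydride formed from Ru[(S,S)-TsDPEN](p-cymene) attacks one carbonyl face with the alkyne as the π-directing group, which gives the 13S propargylic alcohol and leaves the C=C bonds alone.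

Step 18
Reactants: 25 (4S,5S)-4-[(2S,7R)-2-hydroxy-7-methyl-7-(triethylsilyloxy)non-8-en-3-yn-1-yl]-3-methylidene-5-[(1E)-2-methylpenta-1,4-dien-1-yl]oxolan-2-one
Product: 26 (4S,5S)-4-[(2S,3Z,7R)-2-hydroxy-7-methyl-3-(tributylstannyl)-7-(triethylsilyloxy)nona-3,8-dien-1-yl]-3-methylidene-5-[(1E)-2-methylpenta-1,4-dien-1-yl]oxolan-2-one
Conditions: [Cp*RuCl]4 (2.5 mol %), Bu3SnH (1.1 equiv, slow addition), CH2Cl2, rt
Reagents that add atoms: tributyltin hydride, CCCC[SnH](CCCC)CCCC
Why: In this [Cp*RuCl]4-catalysed trans-hydrostannation a hydrogen bond between the propargylic OH and the chloride ligand steers tin to the proximal alkyne carbon (C12) and hydrogen adds anti at C11, so that the C10 chain and C13 end up trans.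

Step 19
Reactants: 26 (4S,5S)-4-[(2S,3Z,7R)-2-hydroxy-7-methyl-3-(tributylstannyl)-7-(triethylsilyloxy)nona-3,8-dien-1-yl]-3-methylidene-5-[(1E)-2-methylpenta-1,4-dien-1-yl]oxolan-2-one
Product: 27 (4S,5S)-4-[(2S,3E,7R)-2-hydroxy-3,7-dimethyl-7-(triethylsilyloxy)nona-3,8-dien-1-yl]-3-methylidene-5-[(1E)-2-methylpenta-1,4-dien-1-yl]oxolan-2-one
Conditions: MeI, Cu(O2CC4H3S) (copper thiophene-2-carboxylate, 1.5 equiv), [Bu4N][Ph2PO2] (1.5 equiv), Pd(PPh3)4 (5 mol %), DMF, rt
Reagents that add atoms: methyl iodide, CI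
Why: This Stille-type methylation mediated by Pd(PPh3)4 and Cu(O2CC4H3S), with the phosphinate as tin scavenger, replaces tin by methyl with retention and completes the E-trisubstituted C11=C12 alkene.

Step 20
Reactants: 27 (4S,5S)-4-[(2S,3E,7R)-2-hydroxy-3,7-dimethyl-7-(triethylsilyloxy)nona-3,8-dien-1-yl]-3-methylidene-5-[(1E)-2-methylpenta-1,4-dien-1-yl]oxolan-2-one
Product: 28 (4S,5S)-4-{(2S)-2-hydroxy-2-[(2S,3S)-2-methyl-3-[(3R)-3-methyl-3-(triethylsilyloxy)pent-4-en-1-yl]oxiran-2-yl]ethyl}-3-methylidene-5-[(1E)-2-methylpenta-1,4-dien-1-yl]oxolan-2-one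
Conditions: VO(acac)2 (5 mol %), t-BuOOH (1.5 equiv, decane), CH2Cl2, 0 °C to rt
Reagents that add atoms: tert-butyl hydroperoxide, CC(C)(C)OO
Why: This hydroxyl-directed VO(acac)2-catalysed epoxidation reacts only at the allylic alcohol alkene and, because A(1,2) strain with the C12 methyl holds the C13–H in the alkene plane, delivers oxygen to the face that gives the erythro epoxy alcohol, which is 11S,12S in target numbering.

Step 21
Reactants: 28 (4S,5S)-4-{(2S)-2-hydroxy-2-[(2S,3S)-2-methyl-3-[(3R)-3-methyl-3-(triethylsilyloxy)pent-4-en-1-yl]oxiran-2-yl]ethyl}-3-methylidene-5-[(1E)-2-methylpenta-1,4-dien-1-yl]oxolan-2-one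
Product: 29 (1S)-1-{(2R,3S)-2-methyl-3-[(3R)-3-methyl-3-(triethylsilyloxy)pent-4-en-1-yl]oxiran-2-yl}-2-{(2S,3S)-4-methylidene-2-[(1E)-2-methylpenta-1,4-dien-1-yl]-5-oxooxolan-3-yl}ethyl acetate
Conditions: Ac2O, pyridine, DMAP (cat.), CH2Cl2, 0 °C to rt
Reagents that add atoms: acetic anhydride, CC(=O)OC(C)=O
Why: DMAP-catalysed acylation of the secondary alcohol installs the C13 acetate while the tertiary C8 oxygen is still silylated.

Step 22
Reactants: 29 (1S)-1-{(2R,3S)-2-methyl-3-[(3R)-3-methyl-3-(triethylsilyloxy)pent-4-en-1-yl]oxiran-2-yl}-2-{(2S,3S)-4-methylidene-2-[(1E)-2-methylpenta-1,4-dien-1-yl]-5-oxooxolan-3-yl}ethyl acetate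
Product: 30 (1S)-1-{(2R,3S)-3-[(3R)-3-hydroxy-3-methylpent-4-en-1-yl]-2-methyloxiran-2-yl}-2-{(2S,3S)-4-methylidene-2-[(1E)-2-methylpenta-1,4-dien-1-yl]-5-oxooxolan-3-yl}ethyl acetate
Conditions: Bu4NF, AcOH (1:1, 3 equiv), THF, 0 °C to rt
Reagents that add atoms: none
Why: Acetic acid-buffered fluoride cleaves the tertiary triethylsilyl ether (desilylation) without acetate cleavage, epoxide opening or addition to the α-methylene lactone.

Step 23
Reactants: 30 (1S)-1-{(2R,3S)-3-[(3R)-3-hydroxy-3-methylpent-4-en-1-yl]-2-methyloxiran-2-yl}-2-{(2S,3S)-4-methylidene-2-[(1E)-2-methylpenta-1,4-dien-1-yl]-5-oxooxolan-3-yl}ethyl acetate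
Product: 31 CNP0288879.3
Conditions: second-generation Hoveyda–Grubbs catalyst RuCl2(H2IMes)(=CH-C6H4-2-O-i-Pr) (10 mol %, in portions), 1,4-benzoquinone (20 mol %), toluene (0.5 mM), 70 °C, argon sparge
Reagents that add atoms: none
Why: Ring-closing metathesis of the two monosubstituted alkenes closes the 14-membered ring at C6=C7 under high dilution, the macrocycle and the adjacent quaternary C8 favouring the E alkene, while the trisubstituted alkene, the α-methylene lactone and the epoxide are poor metathesis partners.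

## Compound list

1 | (R)-linalool, (3R)-3,7-dimethylocta-1,6-dien-3-ol | C=C[C@](C)(O)CCC=C(C)C | starting material
2 | triethyl{[(3R)-3,7-dimethylocta-1,6-dien-3-yl]oxy}silane | C=C[C@](C)(O[Si](CC)(CC)CC)CCC=C(C)C | intermediate
3 | (6R)-2,6-dimethyl-6-(triethylsilyloxy)oct-7-ene-2,3-diol (C3 epimers) | C=C[C@](C)(O[Si](CC)(CC)CC)CCC(O)C(C)(C)O | intermediate
4 | (4R)-4-methyl-4-(triethylsilyloxy)hex-5-enal | C=C[C@](C)(O[Si](CC)(CC)CC)CCC=O | intermediate
5 | (3R)-3-methyl-3-(triethylsilyloxy)hept-1-en-6-yne | C=C[C@](C)(O[Si](CC)(CC)CC)CCC#C | intermediate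
6 | propane-1,3-diol | OCCCO | starting material
7 | 3-(tert-butyldimethylsilyloxy)propan-1-ol | OCCCO[Si](C)(C)C(C)(C)C | intermediate
8 | 3-(tert-butyldimethylsilyloxy)propanal | O=CCCO[Si](C)(C)C(C)(C)C | intermediate
9 | methyl acrylate | C=CC(=O)OC | starting material
10 | methyl 5-(tert-butyldimethylsilyloxy)-3-hydroxy-2-methylidenepentanoate (racemic) | C=C(C(=O)OC)C(O)CCO[Si](C)(C)C(C)(C)C | intermediate
11 | methyl (2Z)-2-(bromomethyl)-5-(tert-butyldimethylsilyloxy)pent-2-enoate | COC(=O)/C(CBr)=C/CCO[Si](C)(C)C(C)(C)C | intermediate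
12 | prop-2-yn-1-ol | C#CCO | starting material
13 | allyl bromide | C=CCBr | starting material
14 | hex-5-en-2-yn-1-ol | C=CCC#CCO | intermediate
15 | sodium 2,2-bis(2-methoxyethoxy)-3-(prop-2-en-1-yl)-2,5-dihydro-1,2-oxaaluminol-2-uide (cyclic vinylalanate, not isolated) | [Na+].C=CCC1=CCO[Al-]1(OCCOC)OCCOC | intermediate
16 | (2Z)-3-iodohexa-2,5-dien-1-ol | C=CC/C(I)=C/CO | intermediate
17 | (2E)-3-methylhexa-2,5-dien-1-ol | C=CC/C(C)=C/CO | intermediate
18 | (2E)-3-methylhexa-2,5-dienal | C=CC/C(C)=C/C=O | intermediate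
19 | methyl (3S,4S,5E)-3-[2-(tert-butyldimethylsilyloxy)ethyl]-4-hydroxy-6-methyl-2-methylidenenona-5,8-dienoate (syn hydroxy ester, not isolated) | C=C(C(=O)OC)[C@H](CCO[Si](C)(C)C(C)(C)C)[C@@H](O)/C=C(\C)CC=C | intermediate
20 | (4S,5S)-4-[2-(tert-butyldimethylsilyloxy)ethyl]-3-methylidene-5-[(1E)-2-methylpenta-1,4-dien-1-yl]oxolan-2-one | C=C1C(=O)O[C@@H](/C=C(\C)CC=C)[C@H]1CCO[Si](C)(C)C(C)(C)C | intermediate
21 | (4S,5S)-4-(2-hydroxyethyl)-3-methylidene-5-[(1E)-2-methylpenta-1,4-dien-1-yl]oxolan-2-one | C=C1C(=O)O[C@@H](/C=C(\C)CC=C)[C@H]1CCO | intermediate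
22 | 2-[(2S,3S)-4-methylidene-2-[(1E)-2-methylpenta-1,4-dien-1-yl]-5-oxooxolan-3-yl]acetic acid | C=C1C(=O)O[C@@H](/C=C(\C)CC=C)[C@H]1CC(=O)O | intermediate
23 | 2-[(2S,3S)-4-methylidene-2-[(1E)-2-methylpenta-1,4-dien-1-yl]-5-oxooxolan-3-yl]acetyl chloride (not isolated) | C=C1C(=O)O[C@@H](/C=C(\C)CC=C)[C@H]1CC(=O)Cl | intermediate
24 | (4S,5S)-3-methylidene-5-[(1E)-2-methylpenta-1,4-dien-1-yl]-4-[(7R)-7-methyl-2-oxo-7-(triethylsilyloxy)non-8-en-3-yn-1-yl]oxolan-2-one | C=C1C(=O)O[C@@H](/C=C(\C)CC=C)[C@H]1CC(=O)C#CCC[C@@](C)(O[Si](CC)(CC)CC)C=C | intermediate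
25 | (4S,5S)-4-[(2S,7R)-2-hydroxy-7-methyl-7-(triethylsilyloxy)non-8-en-3-yn-1-yl]-3-methylidene-5-[(1E)-2-methylpenta-1,4-dien-1-yl]oxolan-2-one | C=C1C(=O)O[C@@H](/C=C(\C)CC=C)[C@H]1C[C@H](O)C#CCC[C@@](C)(O[Si](CC)(CC)CC)C=C | intermediate
26 | (4S,5S)-4-[(2S,3Z,7R)-2-hydroxy-7-methyl-3-(tributylstannyl)-7-(triethylsilyloxy)nona-3,8-dien-1-yl]-3-methylidene-5-[(1E)-2-methylpenta-1,4-dien-1-yl]oxolan-2-one | C=C1C(=O)O[C@@H](/C=C(\C)CC=C)[C@H]1C[C@H](O)/C(=C/CC[C@@](C)(O[Si](CC)(CC)CC)C=C)[Sn](CCCC)(CCCC)CCCC | intermediate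
27 | (4S,5S)-4-[(2S,3E,7R)-2-hydroxy-3,7-dimethyl-7-(triethylsilyloxy)nona-3,8-dien-1-yl]-3-methylidene-5-[(1E)-2-methylpenta-1,4-dien-1-yl]oxolan-2-one | C=C1C(=O)O[C@@H](/C=C(\C)CC=C)[C@H]1C[C@H](O)/C(C)=C/CC[C@@](C)(O[Si](CC)(CC)CC)C=C | intermediate
28 | (4S,5S)-4-{(2S)-2-hydroxy-2-[(2S,3S)-2-methyl-3-[(3R)-3-methyl-3-(triethylsilyloxy)pent-4-en-1-yl]oxiran-2-yl]ethyl}-3-methylidene-5-[(1E)-2-methylpenta-1,4-dien-1-yl]oxolan-2-one (same geometry as 11S,12R,13S of the target; the C12 label becomes R once O13 is acylated) | C=C1C(=O)O[C@@H](/C=C(\C)CC=C)[C@H]1C[C@H](O)[C@]2(C)O[C@H]2CC[C@@](C)(O[Si](CC)(CC)CC)C=C | intermediate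
29 | (1S)-1-{(2R,3S)-2-methyl-3-[(3R)-3-methyl-3-(triethylsilyloxy)pent-4-en-1-yl]oxiran-2-yl}-2-{(2S,3S)-4-methylidene-2-[(1E)-2-methylpenta-1,4-dien-1-yl]-5-oxooxolan-3-yl}ethyl acetate | C=C1C(=O)O[C@@H](/C=C(\C)CC=C)[C@H]1C[C@H](OC(C)=O)[C@]2(C)O[C@H]2CC[C@@](C)(O[Si](CC)(CC)CC)C=C | intermediate
30 | (1S)-1-{(2R,3S)-3-[(3R)-3-hydroxy-3-methylpent-4-en-1-yl]-2-methyloxiran-2-yl}-2-{(2S,3S)-4-methylidene-2-[(1E)-2-methylpenta-1,4-dien-1-yl]-5-oxooxolan-3-yl}ethyl acetate | C=C1C(=O)O[C@@H](/C=C(\C)CC=C)[C@H]1C[C@H](OC(C)=O)[C@]2(C)O[C@H]2CC[C@@](C)(O)C=C | intermediate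
31 | CNP0288879.3, (1S,2S,3E,6E,8R,11S,12R,13S)-13-acetoxy-11,12-epoxy-8-hydroxycembra-3,6,15(17)-trien-16,2-olide | C=C1C(=O)O[C@H]2/C=C(\C)C/C=C/[C@](C)(O)CC[C@@H]3O[C@@]3(C)[C@@H](OC(C)=O)C[C@@H]12 | target

## Step count

Total: 23 steps. Longest linear sequence: 15 steps (propane-1,3-diol 6 to 31 through steps 5–8 and 13–23; the branch from propargyl alcohol through steps 9–12 and 13–23 is equally long; the linalool branch is 12 steps).

## Three steps most likely to fail, with fallbacks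

Step 23 (ring-closing metathesis). The C7 vinyl group sits on a quaternary carbinol, so ring closure may lose to oligomerisation or give an E/Z mixture. The free C8-OH could also open the epoxide at 70 °C. Fallback, setting out from 27 and coming back at 31: close the ring before the oxirane and the acetate exist and oxidise on the macrocycle. Bu4NF/AcOH on 27 gives the seco diol (4S,5S)-4-[(2S,3E,7R)-2,7-dihydroxy-3,7-dimethylnona-3,8-dien-1-yl]-3-methylidene-5-[(1E)-2-methylpenta-1,4-dien-1-yl]oxolan-2-one F1. Ring-closing metathesis with the step 23 catalyst gives the macrocyclic diol (1S,2S,3E,6E,8R,11E,13S)-8,13-dihydroxycembra-3,6,11,15(17)-tetraen-16,2-olide F2. Ti(O-i-Pr)4, L-(+)-diisopropyl tartrate and t-BuOOH (4 Å sieves, CH2Cl2, −20 °C) then epoxidise only the secondary allylic alcohol. The tertiary allylic C8-OH is inert to this reagent, and the tartrate is matched with 13S and attacks the same erythro face. This gives the epoxy diol 13-O-deacetyl-31 F3, and Ac2O/pyridine at 0 °C acetylates only the secondary hydroxyl to give 31.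

Step 18 (trans-hydrostannation, with the methylation of step 19). The substrate carries five C=C bonds and a 1,6-enyne unit. Tin may go in part to the distal carbon, and the α-stannyl allylic alcohol can protodestannylate. Fallback, setting out from acid chloride 23 and aldehyde 4 and coming back at 27: build C11=C12 by Wittig olefination with the methyl group already in place. Chloride 23 is added at −78 °C to 2 equiv of Ph3P=CHCH3 (from [Ph3PEt]Br and KN(SiMe3)2, THF) to give the stabilised keto ylide (4S,5S)-3-methylidene-5-[(1E)-2-methylpenta-1,4-dien-1-yl]-4-[2-oxo-3-(triphenyl-λ5-phosphanylidene)butyl]oxolan-2-one F4. Heating F4 with 4 in toluene (90 °C) gives the E enone (4S,5S)-4-[(3E,7R)-3,7-dimethyl-2-oxo-7-(triethylsilyloxy)nona-3,8-dien-1-yl]-3-methylidene-5-[(1E)-2-methylpenta-1,4-dien-1-yl]oxolan-2-one F5. Corey–Bakshi–Shibata reduction with (R)-2-methyl-CBS-oxazaborolidine and catecholborane (toluene, −78 °C, alkenyl as the large group) gives the 13S alcohol 27. Steps 4 and 16–19 are then not needed.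

Step 13 (catalytic asymmetric chromium allylation). Enantio- and diastereoselectivity with a γ-substituted bromide and an enal are not assured, and the amine may isomerise the skipped dienal. Fallback, setting out from 11 and 18 and coming back at 20: replace the redox allylation by an acid-catalysed allylboration. Pd2(dba)3 (cat.) and B2pin2 in DMSO at 50 °C convert 11 into methyl (2E)-5-(tert-butyldimethylsilyloxy)-2-[(4,4,5,5-tetramethyl-1,3,2-dioxaborolan-2-yl)methyl]pent-2-enoate F6. F6 adds to 18 under catalysis by a chiral BINOL-derived phosphoric acid (3,3'-bis(2,4,6-triisopropylphenyl) type, the enantiomer that gives Re-face attack, toluene, −30 °C to rt). The closed chair transition state, with the chain cis to CH2B, gives the syn hydroxy ester 19, and TsOH·H2O lactonises it to 20.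

## Further compounds

F1 | step 23 | (4S,5S)-4-[(2S,3E,7R)-2,7-dihydroxy-3,7-dimethylnona-3,8-dien-1-yl]-3-methylidene-5-[(1E)-2-methylpenta-1,4-dien-1-yl]oxolan-2-one | C=C1C(=O)O[C@@H](/C=C(\C)CC=C)[C@H]1C[C@H](O)/C(C)=C/CC[C@@](C)(O)C=C
F2 | step 23 | (1S,2S,3E,6E,8R,11E,13S)-8,13-dihydroxycembra-3,6,11,15(17)-tetraen-16,2-olide | C=C1C(=O)O[C@H]2/C=C(\C)C/C=C/[C@](C)(O)CC/C=C(\C)[C@@H](O)C[C@@H]12
F3 | step 23 | 13-O-deacetyl-31, (1S,2S,3E,6E,8R,11S,12S,13S)-11,12-epoxy-8,13-dihydroxycembra-3,6,15(17)-trien-16,2-olide | C=C1C(=O)O[C@H]2/C=C(\C)C/C=C/[C@](C)(O)CC[C@@H]3O[C@@]3(C)[C@@H](O)C[C@@H]12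
F4 | step 18 | (4S,5S)-3-methylidene-5-[(1E)-2-methylpenta-1,4-dien-1-yl]-4-[2-oxo-3-(triphenyl-λ5-phosphanylidene)butyl]oxolan-2-one | C=C1C(=O)O[C@@H](/C=C(\C)CC=C)[C@H]1CC(=O)C(C)=P(c2ccccc2)(c2ccccc2)c2ccccc2
F5 | step 18 | (4S,5S)-4-[(3E,7R)-3,7-dimethyl-2-oxo-7-(triethylsilyloxy)nona-3,8-dien-1-yl]-3-methylidene-5-[(1E)-2-methylpenta-1,4-dien-1-yl]oxolan-2-one | C=C1C(=O)O[C@@H](/C=C(\C)CC=C)[C@H]1CC(=O)/C(C)=C/CC[C@@](C)(O[Si](CC)(CC)CC)C=C
F6 | step 13 | methyl (2E)-5-(tert-butyldimethylsilyloxy)-2-[(4,4,5,5-tetramethyl-1,3,2-dioxaborolan-2-yl)methyl]pent-2-enoate | COC(=O)/C(CB1OC(C)(C)C(C)(C)O1)=C/CCO[Si](C)(C)C(C)(C)C
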